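**Plan**

1. Numbering (kept for the corresponding atoms of all intermediates): ring A = C1–C5 and C10 (gem-dimethyl on C4, carbinol C5); ring B = C5–C10 (CHMe at C8, quaternary C9); C11 = benzylic carbon.
2. Cuts, in retrosynthetic order: the quinone (from a 2,6-dihydroxy-3,5-dimethoxyaryl ring by oxidation); the C11–aryl bond (aryllithium plus lactone carbonyl); the C5–O and C3–C4 bonds (one cationic event); ring B (C9–C10 Knoevenagel, C8–C9 Roskamp, C5–C6 Michael).
3. Enabling feature: C5 is a tertiary carbinol flanked by the gem-dimethyl carbon C4 of ring A and 1,3-diaxial to the C9 arm C11 on ring B. Ring A is therefore the Wagner–Meerwein ring-expansion product of a trans-hydrindane (five-membered ring C5, C10, C1, C2, C3) carrying C4 as an angular C(CH3)2OH group on C5; the relocated C5 cation is caught by a carboxyl group at C11 (γ-lactone tether).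
4. Forward order: five-membered ring (bought), ring B, then ring A by ring expansion together with the temporary lactone ring, then the arene. The C11 oxygen is removed by ionic hydrogenation, and the quinone is made last.
5. Stereochemistry: C5 of the hydrindane comes from an organocatalytic Michael addition and relays to C10 (hydride), C9 (methylation) and C8 (hydrogenation), each anti to the axial ester groups. C5 is then erased in the key step and reset by the lactone tether, cis to C11.

Key step: step 8

Remark: 19 is written as the open hydroxy ketone; its ring-closed lactol tautomer would react in the same way in step 12.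

**Route**

Step 1
Reactants: 1 methyl 2-oxocyclopentane-1-carboxylate; 2 acrolein
Product: 3 methyl (1R)-2-oxo-1-(3-oxopropyl)cyclopentane-1-carboxylate
Conditions: 6'-hydroxy cinchona catalyst (9-O-benzylcupreine or its pseudoenantiomer 9-O-benzylcupreidine, whichever delivers the (R)-adduct, 10 mol %), CH2Cl2, −24 °C
Reagents that add atoms: none
Why: The Michael addition of an α-substituted cyclic β-keto ester to an enal under bifunctional cinchona catalysis is a known enantioselective reaction type and should set the quaternary centre C5 under catalyst control.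

Step 2
Reactants: 3 methyl (1R)-2-oxo-1-(3-oxopropyl)cyclopentane-1-carboxylate; 4 tert-butyl diazoacetate
Product: 5 methyl (1R)-1-(5-tert-butoxy-3,5-dioxopentyl)-2-oxocyclopentane-1-carboxylate
Conditions: SnCl2 (10 mol %), CH2Cl2, rt
Reagents that add atoms: none
Why: The Roskamp homologation should convert the aldehyde into the β-keto ester with loss of N2 and leave the less electrophilic ketone and the methyl ester untouched.

Step 3
Reactants: 5 methyl (1R)-1-(5-tert-butoxy-3,5-dioxopentyl)-2-oxocyclopentane-1-carboxylate
Product: 6 4-tert-butyl 7a-methyl (7aR)-5-oxo-1,2,3,5,6,7-hexahydro-7aH-indene-4,7a-dicarboxylate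
Conditions: piperidine (20 mol %), AcOH (20 mol %), toluene, reflux, water separator
Reagents that add atoms: none
Why: An intramolecular Knoevenagel condensation of the active methylene C9 onto the cyclopentanone carbonyl C10 should close ring B as the tetrasubstituted alkylidene β-keto ester, as in the aldol step of a Robinson annulation.

Step 4
Reactants: 6 4-tert-butyl 7a-methyl (7aR)-5-oxo-1,2,3,5,6,7-hexahydro-7aH-indene-4,7a-dicarboxylate
Product: 8 4-tert-butyl 7a-methyl (3aR,4R,7aR)-4-methyl-5-oxooctahydro-1H-indene-4,7a-dicarboxylate, via lithium enolate 7 (not isolated)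
Conditions: LiBH(s-Bu)3 (1.1 equiv), THF, −78 °C; then MeI (5 equiv), DMPU, −78 → 0 °C
Reagents that add atoms: iodomethane, CI
Why: In this conjugate reduction–enolate alkylation of a 2-alkylidene 1,3-dicarbonyl compound, hydride should add axially to C10 anti to the angular ester (trans ring fusion) and MeI should attack C9 anti to the same 1,3-diaxial ester, which leaves the C9 ester cis to the angular ester.

Step 5
Reactants: 8 4-tert-butyl 7a-methyl (3aR,4R,7aR)-4-methyl-5-oxooctahydro-1H-indene-4,7a-dicarboxylate
Product: 9 4-tert-butyl 7a-methyl (3aR,4R,7aR)-4-methyl-5-methylideneoctahydro-1H-indene-4,7a-dicarboxylate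
Conditions: Ph3PCH3Br (3 equiv), KOt-Bu (2.8 equiv), toluene, 90 °C
Reagents that add atoms: methylenetriphenylphosphorane, C=P(c1ccccc1)(c1ccccc1)c1ccccc1
Why: Wittig methylenation under salt-free, hot conditions is the usual answer to a ketone next to a quaternary carbon, and both hindered esters should be inert to the ylide.

Step 6
Reactants: 9 4-tert-butyl 7a-methyl (3aR,4R,7aR)-4-methyl-5-methylideneoctahydro-1H-indene-4,7a-dicarboxylate
Product: 10 4-tert-butyl 7a-methyl (3aR,4S,5S,7aR)-4,5-dimethyloctahydro-1H-indene-4,7a-dicarboxylate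
Conditions: H2 (1 atm), Pd/C (10 %), EtOAc, rt
Reagents that add atoms: none
Why: Heterogeneous hydrogenation of the 1,1-disubstituted alkene should deliver hydrogen to C8 from the face opposite the axial C9 ester, so the C8 methyl ends equatorial and cis to that ester.

Step 7
Reactants: 10 4-tert-butyl 7a-methyl (3aR,4S,5S,7aR)-4,5-dimethyloctahydro-1H-indene-4,7a-dicarboxylate
Product: 12 tert-butyl (3aR,4S,5S,7aR)-7a-(2-hydroxypropan-2-yl)-4,5-dimethyloctahydro-1H-indene-4-carboxylate, via methyl ketone 11 (not isolated)
Conditions: MeLi (4 equiv), Et2O, −78 → 0 °C; aq NH4Cl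
Reagents that add atoms: methyllithium, [Li]C
Why: Double addition of MeLi should convert the methyl ester into the tertiary carbinol C4, while the pivalate-like tert-butyl ester is far less electrophilic and neither ester has an α-hydrogen.

Step 8
Reactants: 12 tert-butyl (3aR,4S,5S,7aR)-7a-(2-hydroxypropan-2-yl)-4,5-dimethyloctahydro-1H-indene-4-carboxylate
Product: 14 γ-lactone of (1S,2S,4aR,8aS)-4a-hydroxy-1,2,5,5-tetramethyldecahydronaphthalene-1-carboxylic acid, via hydroxy acid 13 (not isolated)
Conditions: CF3CO2H/CH2Cl2 (1:4), 0 °C → rt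
Reagents that add atoms: none
Why: Acid cleaves the tert-butyl ester to acid 13 and ionises the tertiary carbinol to the C4 dimethylcarbinyl cation; the C3–C5 bond of the cyclopentane then migrates to C4 (1,2-alkyl shift, cyclopentylcarbinyl to cyclohexyl), which forms the C3–C4 bond, enlarges the five-membered ring to ring A and moves the charge to the ring-fusion carbon C5, where the 1,3-diaxial C9 carboxyl group closes the C5–O bond. The closest known reaction type is the acid-promoted Wagner–Meerwein ring expansion of cycloalkyl dimethyl carbinols, combined with the rearrangement–lactonisation of terpenoid acids in which a relocated tertiary cation is captured by a carboxyl group. Ring A closes by ring expansion from five to six atoms, and the γ-lactone closes by capture of the C5 cation across the 1,3-diaxial positions of ring B (five-membered ring, 6-oxabicyclo[3.2.1]octan-7-one type). The new stereocentre C5 is controlled by the tether: the carboxyl group on C9 can reach C5 only from its own face, so the oxygen should end cis to C11 and trans to H10 (trans-decalin), while the earlier C5 configuration, which served only as a relay, is erased. The step needs migration of C3 and not of C6 or C10, which relief of cyclopentane strain should secure (a C6 shift would give a cycloheptane, a C10 shift a bridged cation), and it needs capture of the C5 cation before a hydride shift from C10, which the neighbouring carboxyl group should secure; an isomeric δ-lactone or isopropenyl acid formed on the way re-enters through the same C4 cation.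

Step 9
Reactants: 15 1,5-dibromo-2,4-dimethoxybenzene
Product: 16 4,6-dimethoxybenzene-1,3-diol
Conditions: Pd2(dba)3 (2 mol %), t-BuXPhos (8 mol %), KOH (6 equiv), 1,4-dioxane/H2O, 100 °C, argon; then aq HCl
Reagents that add atoms: potassium hydroxide, [K+].[OH-]
Why: Palladium-catalysed hydroxylation of aryl bromides with KOH and a bulky biarylphosphine is a known C–O coupling and should replace both bromides.

Step 10
Reactants: 16 4,6-dimethoxybenzene-1,3-diol
Product: 17 1,5-dimethoxy-2,4-bis(methoxymethoxy)benzene
Conditions: NaH (2.4 equiv), MOMCl (2.4 equiv), THF/DMF, 0 °C → rt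
Reagents that add atoms: chloromethyl methyl ether, COCCl
Why: Williamson-type alkylation of both phenoxides installs acid-labile MOM ethers that also direct the later metalation to the position between them.

Step 11
Reactants: 17 1,5-dimethoxy-2,4-bis(methoxymethoxy)benzene; 14 γ-lactone of (1S,2S,4aR,8aS)-4a-hydroxy-1,2,5,5-tetramethyldecahydronaphthalene-1-carboxylic acid
Product: 19 [2,6-bis(methoxymethoxy)-3,5-dimethoxyphenyl][(1S,2S,4aR,8aS)-4a-hydroxy-1,2,5,5-tetramethyldecahydronaphthalen-1-yl]methanone, via aryllithium 18 (not isolated)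
Conditions: 17 (1.5 equiv), n-BuLi (1.4 equiv), TMEDA, THF, 0 °C; then 14, −78 → 0 °C; aq NH4Cl
Reagents that add atoms: none
Why: Directed ortho-metalation between the two MOM ethers, followed by a single addition of the aryllithium to the lactone carbonyl (no α-hydrogen, stable tetrahedral alkoxide), is the reaction type used for aryl C-glycosides from lactones; it should form the C11–aryl bond and free the C5 alkoxide.

Step 12
Reactants: 19 [2,6-bis(methoxymethoxy)-3,5-dimethoxyphenyl][(1S,2S,4aR,8aS)-4a-hydroxy-1,2,5,5-tetramethyldecahydronaphthalen-1-yl]methanone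
Product: 20 2-{[(1S,2S,4aR,8aS)-4a-hydroxy-1,2,5,5-tetramethyldecahydronaphthalen-1-yl]methyl}-4,6-dimethoxybenzene-1,3-diol
Conditions: Et3SiH (6 equiv), CF3CO2H (10 equiv), CH2Cl2, −20 → 0 °C
Reagents that add atoms: none
Why: In this ionic hydrogenation the silane should reduce first the cyclic oxocarbenium ion formed from the ketone and the C5 hydroxyl and then the benzylic cation (stabilised by the electron-rich arene) to the C11 methylene, leaving the tertiary C5–O bond intact, while the acid cleaves both MOM ethers.

Step 13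
Reactants: 20 2-{[(1S,2S,4aR,8aS)-4a-hydroxy-1,2,5,5-tetramethyldecahydronaphthalen-1-yl]methyl}-4,6-dimethoxybenzene-1,3-diol
Product: 21 2-hydroxy-3-{[(1S,2S,4aR,8aS)-4a-hydroxy-1,2,5,5-tetramethyldecahydronaphthalen-1-yl]methyl}-5-methoxycyclohexa-2,5-diene-1,4-dione
Conditions: PhI(OAc)2 (1.1 equiv), MeCN/H2O (2:1), 0 °C
Reagents that add atoms: water, O
Why: Oxidative demethylation of a para-methoxyphenol should give the para-quinone, and because the arene is symmetric either phenol leads to the same 2-hydroxy-5-methoxyquinone.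

**Compound list**

1 | methyl 2-oxocyclopentane-1-carboxylate | COC(=O)C1CCCC1=O | starting material
2 | acrolein | C=CC=O | starting material
3 | methyl (1R)-2-oxo-1-(3-oxopropyl)cyclopentane-1-carboxylate | COC(=O)[C@@]1(CCC=O)CCCC1=O | intermediate
4 | tert-butyl diazoacetate | CC(C)(C)OC(=O)C=[N+]=[N-] | starting material
5 | methyl (1R)-1-(5-tert-butoxy-3,5-dioxopentyl)-2-oxocyclopentane-1-carboxylate | COC(=O)[C@@]1(CCC(=O)CC(=O)OC(C)(C)C)CCCC1=O | intermediate
6 | 4-tert-butyl 7a-methyl (7aR)-5-oxo-1,2,3,5,6,7-hexahydro-7aH-indene-4,7a-dicarboxylate | COC(=O)[C@@]12CCCC1=C(C(=O)OC(C)(C)C)C(=O)CC2 | intermediate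
7 | lithium (3aR,7aR)-4-(tert-butoxycarbonyl)-7a-(methoxycarbonyl)-2,3,3a,6,7,7a-hexahydro-1H-inden-5-olate (lithium enolate) | COC(=O)[C@@]12CCC[C@H]1C(C(=O)OC(C)(C)C)=C([O-])CC2.[Li+] | intermediate
8 | 4-tert-butyl 7a-methyl (3aR,4R,7aR)-4-methyl-5-oxooctahydro-1H-indene-4,7a-dicarboxylate | COC(=O)[C@@]12CCC[C@H]1[C@@](C)(C(=O)OC(C)(C)C)C(=O)CC2 | intermediate
9 | 4-tert-butyl 7a-methyl (3aR,4R,7aR)-4-methyl-5-methylideneoctahydro-1H-indene-4,7a-dicarboxylate | COC(=O)[C@@]12CCC[C@H]1[C@@](C)(C(=O)OC(C)(C)C)C(=C)CC2 | intermediate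
10 | 4-tert-butyl 7a-methyl (3aR,4S,5S,7aR)-4,5-dimethyloctahydro-1H-indene-4,7a-dicarboxylate | COC(=O)[C@@]12CCC[C@H]1[C@@](C)(C(=O)OC(C)(C)C)[C@@H](C)CC2 | intermediate
11 | tert-butyl (3aR,4S,5S,7aR)-7a-acetyl-4,5-dimethyloctahydro-1H-indene-4-carboxylate (methyl ketone) | CC(=O)[C@@]12CCC[C@H]1[C@@](C)(C(=O)OC(C)(C)C)[C@@H](C)CC2 | intermediate
12 | tert-butyl (3aR,4S,5S,7aR)-7a-(2-hydroxypropan-2-yl)-4,5-dimethyloctahydro-1H-indene-4-carboxylate | CC(C)(O)[C@@]12CCC[C@H]1[C@@](C)(C(=O)OC(C)(C)C)[C@@H](C)CC2 | intermediate
13 | (3aR,4S,5S,7aR)-7a-(2-hydroxypropan-2-yl)-4,5-dimethyloctahydro-1H-indene-4-carboxylic acid (hydroxy acid) | CC(C)(O)[C@@]12CCC[C@H]1[C@@](C)(C(=O)O)[C@@H](C)CC2 | intermediate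
14 | γ-lactone of (1S,2S,4aR,8aS)-4a-hydroxy-1,2,5,5-tetramethyldecahydronaphthalene-1-carboxylic acid (carboxyl on C1 to oxygen on C4a) | O=C1O[C@]23CC[C@H](C)[C@@]1(C)[C@@H]2CCCC3(C)C | intermediate
15 | 1,5-dibromo-2,4-dimethoxybenzene | COc1cc(OC)c(Br)cc1Br | starting material
16 | 4,6-dimethoxybenzene-1,3-diol | COc1cc(OC)c(O)cc1O | intermediate
17 | 1,5-dimethoxy-2,4-bis(methoxymethoxy)benzene | COCOc1cc(OCOC)c(OC)cc1OC | intermediate
18 | [2,6-bis(methoxymethoxy)-3,5-dimethoxyphenyl]lithium (aryllithium) | [Li]c1c(OCOC)c(OC)cc(OC)c1OCOC | intermediate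
19 | [2,6-bis(methoxymethoxy)-3,5-dimethoxyphenyl][(1S,2S,4aR,8aS)-4a-hydroxy-1,2,5,5-tetramethyldecahydronaphthalen-1-yl]methanone | COCOc1c(OC)cc(OC)c(OCOC)c1C(=O)[C@@]1(C)[C@@H](C)CC[C@@]2(O)[C@H]1CCCC2(C)C | intermediate
20 | 2-{[(1S,2S,4aR,8aS)-4a-hydroxy-1,2,5,5-tetramethyldecahydronaphthalen-1-yl]methyl}-4,6-dimethoxybenzene-1,3-diol | COc1cc(OC)c(O)c(C[C@@]2(C)[C@@H](C)CC[C@@]3(O)[C@H]2CCCC3(C)C)c1O | intermediate
21 | 2-hydroxy-3-{[(1S,2S,4aR,8aS)-4a-hydroxy-1,2,5,5-tetramethyldecahydronaphthalen-1-yl]methyl}-5-methoxycyclohexa-2,5-diene-1,4-dione | COC1=CC(=O)C(O)=C(C[C@@]2(C)[C@@H](C)CC[C@@]3(O)[C@H]2CCCC3(C)C)C1=O | target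

**Count and risks**

Total steps: 13. Longest linear sequence: 11 steps (steps 1–8 and 11–13); the arene branch is steps 9–10.

Steps most likely to fail:

Step 8. The ionisation is reversible, so the C5 cation may leak into a hydride shift from C10 or loss of H10 (erosion of the ring fusion) before lactonisation, or the system may rest in the unexpanded δ-lactone. The fallback moves the tether to the alcohol oxidation level and makes the capture irreversible. Setting out from 12, LiAlH4 (THF, 0 °C) would reduce the tert-butyl ester to 2-[(3aS,4S,5S,7aR)-4-(hydroxymethyl)-4,5-dimethyloctahydro-7aH-inden-7a-yl]propan-2-ol F1. Brief exposure to BF3·OEt2 (CH2Cl2, −40 °C) would trigger the same carbinol ionisation and 1,2-shift, but the C5 cation would now be trapped by the primary hydroxyl as the bridged ether F2, which does not re-ionise under these conditions. RuCl3 (cat.)/NaIO4 (CCl4/MeCN/H2O) would then oxidise the only ether CH2 group to the carbonyl, and the route is rejoined at 14.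

Step 4. Hydride delivery to the tetrasubstituted C10 may show poor facial selectivity (cis ring fusion), or 1,2-reduction and O-methylation of the enolate may compete. The fallback sets C10 by hydrogenation instead. Setting out from 6, deconjugative α-methylation of the extended enolate (NaH, MeI, THF, 0 °C) would give 4-tert-butyl 7a-methyl (4R,7aR)-4-methyl-5-oxo-1,2,4,5,6,7-hexahydro-7aH-indene-4,7a-dicarboxylate F3, with the methyl anti to the angular ester. Wittig methylenation as in step 5 would give the diene 4-tert-butyl 7a-methyl (4S,7aR)-4-methyl-5-methylidene-1,2,4,5,6,7-hexahydro-7aH-indene-4,7a-dicarboxylate F4. Hydrogenation of both double bonds (H2, PtO2, EtOAc/AcOH) from the face opposite the two axial esters would set C10 and C8 together, and the route is rejoined at 10.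

Step 12. The acid may ionise the liberated tertiary C5 alcohol (elimination or over-reduction), or the second hydride transfer may stall at the crowded benzylic carbon. The fallback avoids carbocations. Setting out from 19, dissolving-metal reduction (Li, NH3/THF, −78 °C, then NH4Cl) would take the aryl ketone to the methylene compound 3-{[(1S,2S,4aR,8aS)-4a-hydroxy-1,2,5,5-tetramethyldecahydronaphthalen-1-yl]methyl}-1,5-dimethoxy-2,4-bis(methoxymethoxy)benzene F5. Dilute HCl in MeOH at room temperature would then remove the MOM ethers, and the route is rejoined at 20.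

Further compounds
F1 | step 8 | 2-[(3aS,4S,5S,7aR)-4-(hydroxymethyl)-4,5-dimethyloctahydro-7aH-inden-7a-yl]propan-2-ol | CC(C)(O)[C@@]12CCC[C@H]1[C@@](C)(CO)[C@@H](C)CC2
F2 | step 8 | bridged ether (C11–O–C5) of (1S,2S,4aR,8aS)-1-(hydroxymethyl)-1,2,5,5-tetramethyldecahydronaphthalen-4a-ol | C1O[C@]23CC[C@H](C)[C@@]1(C)[C@@H]2CCCC3(C)C
F3 | step 4 | 4-tert-butyl 7a-methyl (4R,7aR)-4-methyl-5-oxo-1,2,4,5,6,7-hexahydro-7aH-indene-4,7a-dicarboxylate | COC(=O)[C@@]12CCC=C1[C@@](C)(C(=O)OC(C)(C)C)C(=O)CC2
F4 | step 4 | 4-tert-butyl 7a-methyl (4S,7aR)-4-methyl-5-methylidene-1,2,4,5,6,7-hexahydro-7aH-indene-4,7a-dicarboxylate | COC(=O)[C@@]12CCC=C1[C@@](C)(C(=O)OC(C)(C)C)C(=C)CC2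
F5 | step 12 | 3-{[(1S,2S,4aR,8aS)-4a-hydroxy-1,2,5,5-tetramethyldecahydronaphthalen-1-yl]methyl}-1,5-dimethoxy-2,4-bis(methoxymethoxy)benzene | COCOc1c(OC)cc(OC)c(OCOC)c1C[C@@]1(C)[C@@H](C)CC[C@@]2(O)[C@H]1CCCC2(C)C
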